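The cyclohexane of the lactone-fused core is opened across two bonds, C7–C8 (isopropyl-bearing CH to its ring CH2) and C1–C6 (the two ring-fusion carbons), a [4+2] retron. The vicinal carbon branches C2 (on C1) and C5 (on C6), which the target joins in its seven-membered lactone, are tied beforehand by a three-atom ester tether. An intramolecular Diels–Alder reaction of a dienyl (Z)-enoate then forms both bonds, sets C6/C7 cis from the Z-alkene and C1/C6 trans through the tether-exo mode, and gives a racemic trans-fused γ-lactone. The racemate serves both halves, which are antipodal at C6/C7; a common β-lactone branches to core (acyl transfer) and acyl unit (CO2 loss).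

Key step: step 7

Remark on labels: seco-cadinane numbering is used for both halves (primed for the acyl unit): C7 bears the isopropyl group, C8 and C9 are the ring CH2 groups, C10 is the carbinol carbon, C14 its CH2O, C1 and C6 are the ring-fusion carbons, C2 is the lactone carbonyl, C3 the lactone OCH2, C4=C5 the ring alkene, C15 the carboxyl.

Remark on the chemistry (assumption): the stated configuration makes the acyl unit the mirror image of the core at C6/C7, so both antipodes of one racemic intermediate are needed; they are separated in step 15, where the absolute configuration of each antipode would have to be assigned.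

Step 1
Reactants: 1 prop-2-yn-1-ol
Product: 2 1-methoxy-4-[(prop-2-yn-1-yloxy)methyl]benzene
Conditions: NaH, PMBCl, Bu4NI (cat.), THF, 0 °C to rt
Reagents that add atoms: 4-methoxybenzyl chloride, COc1ccc(CCl)cc1
Why: Williamson ether synthesis on the primary alkoxide installs the PMB group that masks the future C14 hydroxyl.

Step 2
Reactants: 2 PMB propargyl ether
Product: 3 methyl 4-[(4-methoxybenzyl)oxy]but-2-ynoate
Conditions: n-BuLi, THF, −78 °C; then ClCO2Me, −78 to 0 °C
Reagents that add atoms: methyl chloroformate, COC(=O)Cl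
Why: C-acylation of the lithium acetylide with a chloroformate gives the ynoate whose ester carbon becomes C2.

Step 3
Reactants: 3 ynoate
Product: 4 methyl (2Z)-3-{[(4-methoxybenzyl)oxy]methyl}penta-2,4-dienoate
Conditions: CH2=CHMgBr, CuBr·SMe2, THF, −78 °C; then MeOH, aq. NH4Cl, −78 °C
Reagents that add atoms: vinylmagnesium bromide, C=C[Mg]Br
Why: syn-carbocupration of the ynoate and protonation at low temperature with retention place vinyl and H cis, hence CH2OPMB cis to the ester (2Z), which is the diene geometry with C2 on the outside.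

Step 4
Reactants: 4 dienoate
Product: 5 (2Z)-3-{[(4-methoxybenzyl)oxy]methyl}penta-2,4-dien-1-ol
Conditions: DIBAL-H (2.2 equiv), CH2Cl2, −78 °C; Rochelle salt
Reagents that add atoms: none
Why: 1,2-reduction of the enoate by DIBAL-H gives the allylic alcohol without touching the diene or its geometry.

Step 5
Reactants: 6 4-methylpent-2-ynoic acid
Product: 7 (2Z)-4-methylpent-2-enoic acid
Conditions: H2 (1 atm), Pd/CaCO3 poisoned with Pb(OAc)2 (Lindlar catalyst), quinoline, EtOAc, rt
Reagents that add atoms: none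
Why: Lindlar semihydrogenation adds H2 syn to the alkyne and stops at the Z-alkene.

Step 6
Reactants: 5 dienol; 7 Z-acid
Product: 8 (2Z)-3-{[(4-methoxybenzyl)oxy]methyl}penta-2,4-dien-1-yl (2Z)-4-methylpent-2-enoate
Conditions: EDC·HCl, DMAP (0.1 equiv), CH2Cl2, 0 °C
Reagents that add atoms: none
Why: Steglich-type carbodiimide esterification at 0 °C joins alcohol and acid under conditions mild enough to keep both Z-alkenes intact.

Step 7
Reactants: 8 dienyl (Z)-enoate
Product: 9 rac-(3aR,7R,7aS)-4-{[(4-methoxybenzyl)oxy]methyl}-7-(propan-2-yl)-3a,6,7,7a-tetrahydro-2-benzofuran-1(3H)-one (trans-fused lactone with isopropyl cis to the lactone carbonyl carbon)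
Conditions: BHT (cat.), 1,2-dichlorobenzene (0.01 M), 170 °C, sealed tube
Reagents that add atoms: none
Why: Concerted, asynchronous thermal [4+2] cycloaddition of the s-cis 2-substituted diene onto the tethered (Z)-enoate, the closest known reaction type being the intramolecular Diels–Alder reaction of ester-linked 1,3,8-nonatrienes (pentadienyl acrylates). The cyclohexene closes by suprafacial–suprafacial [4+2] addition (bonds C7–C8 and C1–C6), and the five-membered lactone closes as a consequence of the three-atom C2–O–C5 tether in the tether-exo, trans-fused mode, the tether also fixing the regiochemistry. C6 and C7 are set cis by the Z geometry of the dienophile, which is transferred stereospecifically; C1 is set trans to C6 because the ester carbonyl and the Z-isopropyl group both occupy exo positions. The step needs exo over endo closure, which the Z-isopropyl group (it would lie under the diene in the endo mode) and the C10 substituent (it clashes with an endo tether) should secure, and it needs the Z geometry to survive heating, which the absence of acid, base and radicals (BHT) should secure. The adduct is racemic by design, since the two halves of the target need opposite configurations at C6/C7.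

Step 8
Reactants: 9 trans-fused lactone
Product: 10 rac-(3aR,7R,7aS)-4-{[(4-methoxybenzyl)oxy]methyl}-7-(propan-2-yl)-1,3,3a,6,7,7a-hexahydro-2-benzofuran-1-ol (lactol, both anomers)
Conditions: DIBAL-H (1.1 equiv), CH2Cl2, −78 °C
Reagents that add atoms: none
Why: half-reduction of the γ-lactone to the lactol at −78 °C brings C5 to the aldehyde level under non-basic conditions that should not epimerise C6.

Step 9
Reactants: 11 (diethoxyphosphoryl)acetic acid
Product: 12 2-(trimethylsilyl)ethyl (diethoxyphosphoryl)acetate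
Conditions: 2-(trimethylsilyl)ethanol, DCC, DMAP (cat.), CH2Cl2, 0 °C to rt
Reagents that add atoms: 2-(trimethylsilyl)ethanol, C[Si](C)(C)CCO
Why: Steglich esterification installs a fluoride-labile ester for C15 that is orthogonal to PMB ethers, to the lactone and to the ester linkage made later.

Step 10
Reactants: 12 silylethyl phosphonoacetate
Product: 14 2-(trimethylsilyl)ethyl 2-(diethoxyphosphoryl)prop-2-enoate, via hydroxymethyl adduct 13 (not isolated)
Conditions: (CH2O)n, piperidine (cat.), AcOH (cat.), toluene, reflux, Dean–Stark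
Reagents that add atoms: formaldehyde (as paraformaldehyde), C=O
Why: Knoevenagel-type condensation of the phosphonoacetate with formaldehyde and azeotropic dehydration of the hydroxymethyl adduct gives the 2-phosphonoacrylate.

Step 11
Reactants: 10 lactol; 14 phosphonoacrylate
Product: 16 rac-2-(trimethylsilyl)ethyl (2E)-3-[(1R,2R,6R)-2-(hydroxymethyl)-3-{[(4-methoxybenzyl)oxy]methyl}-6-(propan-2-yl)cyclohex-3-en-1-yl]-2-{[(4-methoxybenzyl)oxy]methyl}prop-2-enoate, via sodium phosphonate 15 (not isolated)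
Conditions: 4-methoxybenzyl alcohol, NaH, THF, 0 °C; 14, −20 °C; then 10, −20 °C to rt
Reagents that add atoms: 4-methoxybenzyl alcohol, COc1ccc(CO)cc1
Why: oxa-Michael addition of the PMB alkoxide to the phosphonoacrylate generates the phosphonate carbanion without excess base, and its Horner–Wadsworth–Emmons reaction with the ring-opened lactol should give the trisubstituted enoate with C6 trans to the ester (E), the usual outcome for α-substituted phosphonoacetates and α-branched aldehydes.

Step 12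
Reactants: 16 hydroxy enoate
Product: 17 rac-(1R,5R,6R)-2-{[(4-methoxybenzyl)oxy]methyl}-6-[(1E)-2-{[(4-methoxybenzyl)oxy]methyl}-3-oxo-3-[2-(trimethylsilyl)ethoxy]prop-1-en-1-yl]-5-(propan-2-yl)cyclohex-2-ene-1-carboxylic acid
Conditions: TEMPO (0.2 equiv), PhI(OAc)2 (2.5 equiv), MeCN/H2O, rt
Reagents that add atoms: water, O
Why: TEMPO/PhI(OAc)2 oxidation in wet acetonitrile takes the primary C2 alcohol through the aldehyde hydrate to the acid under near-neutral conditions that leave the β,γ-alkene, C1 and the PMB ethers untouched.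

Step 13
Reactants: 17 β,γ-unsaturated acid
Product: 18 rac-2-(trimethylsilyl)ethyl (2E)-3-[(1R,2R,3R,5R,6S)-5-iodo-6-{[(4-methoxybenzyl)oxy]methyl}-8-oxo-3-(propan-2-yl)-7-oxabicyclo[4.2.0]octan-2-yl]-2-{[(4-methoxybenzyl)oxy]methyl}prop-2-enoate
Conditions: I2, NaHCO3, H2O/CH2Cl2, 0 °C, dark
Reagents that add atoms: iodine, II
Why: kinetic iodolactonisation of the β,γ-unsaturated acid closes the β-lactone by 4-exo attack of the carboxylate on the more substituted alkene carbon C10 from the face of C2 with iodine anti at C9, which sets C10 (oxygen cis to C2, C14 trans).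

Step 14
Reactants: 18 iodo β-lactone
Product: 19 rac-2-(trimethylsilyl)ethyl (2E)-2-{[(4-methoxybenzyl)oxy]methyl}-3-[(1R,2R,3R,6S)-6-{[(4-methoxybenzyl)oxy]methyl}-8-oxo-3-(propan-2-yl)-7-oxabicyclo[4.2.0]octan-2-yl]prop-2-enoate
Conditions: Bu3SnH (3 equiv, 0.5 M), Et3B (cat.), air, toluene, 0 °C to rt
Reagents that add atoms: none
Why: radical chain deiodination at low temperature and high stannane concentration should replace iodine by hydrogen faster than the β-acyloxy radical can rearrange and leaves the β-lactone intact.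

Step 15
Reactants: 19 racemic β-lactone
Product: 20 (1R,2R,3R,6S) enantiomer of 19 (core series) and 21 (1S,2S,3S,6R) enantiomer of 19 (acyl series)
Conditions: preparative SFC on amylose tris(3,5-dimethylphenylcarbamate), CO2/MeCN
Reagents that add atoms: none
Why: chromatographic resolution on a chiral stationary phase separates the antipodes of the last common intermediate, and both are used because core and acyl unit need opposite configurations at C6/C7.

Step 16
Reactants: 20 core-series β-lactone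
Product: 22 2-(trimethylsilyl)ethyl (2E)-2-(hydroxymethyl)-3-[(1R,2R,3R,6S)-6-(hydroxymethyl)-8-oxo-3-(propan-2-yl)-7-oxabicyclo[4.2.0]octan-2-yl]prop-2-enoate
Conditions: DDQ (3 equiv), CH2Cl2/pH 7 buffer, 0 °C
Reagents that add atoms: none
Why: oxidative cleavage of both PMB ethers by DDQ frees the C3 and C14 hydroxyls without touching the β-lactone or the silylethyl ester.

Step 17
Reactants: 22 diol β-lactone
Product: 23 2-(trimethylsilyl)ethyl (5aR,6R,9S,9aR)-9-hydroxy-9-(hydroxymethyl)-1-oxo-6-(propan-2-yl)-1,3,5a,6,7,8,9,9a-octahydro-2-benzoxepine-4-carboxylate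
Conditions: DMAP (0.3 equiv), CH2Cl2 (0.005 M), rt
Reagents that add atoms: none
Why: strain-release transacylation (translactonisation) in which DMAP opens the β-lactone at the acyl carbon and the C3 hydroxyl on the cis-disposed alkene arm closes the seven-membered lactone, the C10–O bond staying intact so that the tertiary alcohol is released with retention, cis to C2, while the C14 hydroxyl on the opposite face cannot reach C2.

Step 18
Reactants: 21 acyl-series β-lactone
Product: 24 2-(trimethylsilyl)ethyl (2E)-2-{[(4-methoxybenzyl)oxy]methyl}-3-[(1R,6S)-3-{[(4-methoxybenzyl)oxy]methyl}-6-(propan-2-yl)cyclohex-2-en-1-yl]prop-2-enoate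
Conditions: xylenes, 140 °C
Reagents that add atoms: none
Why: thermal [2+2] cycloreversion of the cis-fused β-lactone extrudes CO2 and leaves the C1'=C10' alkene, removing C2' and the C1'/C10' stereocentres while C6'/C7' are untouched.

Step 19
Reactants: 24 silylethyl ester of the acyl unit
Product: 25 (2E)-2-{[(4-methoxybenzyl)oxy]methyl}-3-[(1R,6S)-3-{[(4-methoxybenzyl)oxy]methyl}-6-(propan-2-yl)cyclohex-2-en-1-yl]prop-2-enoic acid
Conditions: TBAF, AcOH, THF, rt
Reagents that add atoms: none
Why: fluoride-induced fragmentation of the 2-(trimethylsilyl)ethyl ester (loss of ethene) frees the acid without affecting the PMB ethers.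

Step 20
Reactants: 23 core diol; 25 acyl-unit acid
Product: 26 2-(trimethylsilyl)ethyl (5aR,6R,9S,9aR)-9-hydroxy-9-({[(2E)-2-{[(4-methoxybenzyl)oxy]methyl}-3-[(1R,6S)-3-{[(4-methoxybenzyl)oxy]methyl}-6-(propan-2-yl)cyclohex-2-en-1-yl]prop-2-enoyl]oxy}methyl)-1-oxo-6-(propan-2-yl)-1,3,5a,6,7,8,9,9a-octahydro-2-benzoxepine-4-carboxylate
Conditions: 25, 2,4,6-trichlorobenzoyl chloride, Et3N, THF, rt; then 23, DMAP, toluene, rt
Reagents that add atoms: none
Why: Yamaguchi esterification through the mixed anhydride should acylate the primary C14 hydroxyl in preference to the tertiary C10 hydroxyl and tolerates the hindered trisubstituted enoic acid.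

Step 21
Reactants: 26 fully protected ester
Product: 27 (5aR,6R,9S,9aR)-9-hydroxy-9-({[(2E)-2-{[(4-methoxybenzyl)oxy]methyl}-3-[(1R,6S)-3-{[(4-methoxybenzyl)oxy]methyl}-6-(propan-2-yl)cyclohex-2-en-1-yl]prop-2-enoyl]oxy}methyl)-1-oxo-6-(propan-2-yl)-1,3,5a,6,7,8,9,9a-octahydro-2-benzoxepine-4-carboxylic acid
Conditions: TBAF, AcOH, THF, 0 °C to rt
Reagents that add atoms: none
Why: buffered fluoride removes the silylethyl ester at C15 by β-elimination without hydrolysing the lactone or the new ester.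

Step 22
Reactants: 27 bis-PMB acid
Product: 28 (5aR,6R,9S,9aR)-9-hydroxy-9-({[(2E)-2-(hydroxymethyl)-3-[(1R,6S)-3-(hydroxymethyl)-6-(propan-2-yl)cyclohex-2-en-1-yl]prop-2-enoyl]oxy}methyl)-1-oxo-6-(propan-2-yl)-1,3,5a,6,7,8,9,9a-octahydro-2-benzoxepine-4-carboxylic acid (target)
Conditions: DDQ (3 equiv), CH2Cl2/pH 7 buffer, 0 °C
Reagents that add atoms: none
Why: DDQ cleaves the two allylic PMB ethers of the acyl unit under neutral oxidative conditions to give the target.

Compound list
1 | prop-2-yn-1-ol | C#CCO | starting material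
2 | 1-methoxy-4-[(prop-2-yn-1-yloxy)methyl]benzene | C#CCOCc1ccc(OC)cc1 | intermediate
3 | methyl 4-[(4-methoxybenzyl)oxy]but-2-ynoate | COC(=O)C#CCOCc1ccc(OC)cc1 | intermediate
4 | methyl (2Z)-3-{[(4-methoxybenzyl)oxy]methyl}penta-2,4-dienoate | COC(=O)/C=C(\COCc1ccc(OC)cc1)C=C | intermediate
5 | (2Z)-3-{[(4-methoxybenzyl)oxy]methyl}penta-2,4-dien-1-ol | OC/C=C(\COCc1ccc(OC)cc1)C=C | intermediate
6 | 4-methylpent-2-ynoic acid | CC(C)C#CC(=O)O | starting material
7 | (2Z)-4-methylpent-2-enoic acid | CC(C)/C=C\C(=O)O | intermediate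
8 | (2Z)-3-{[(4-methoxybenzyl)oxy]methyl}penta-2,4-dien-1-yl (2Z)-4-methylpent-2-enoate | CC(C)/C=C\C(=O)OC/C=C(\COCc1ccc(OC)cc1)C=C | intermediate
9 | rac-(3aR,7R,7aS)-4-{[(4-methoxybenzyl)oxy]methyl}-7-(propan-2-yl)-3a,6,7,7a-tetrahydro-2-benzofuran-1(3H)-one (racemate, one enantiomer drawn) | CC(C)[C@H]1CC=C(COCc2ccc(OC)cc2)[C@@H]2COC(=O)[C@@H]12 | intermediate
10 | rac-(3aR,7R,7aS)-4-{[(4-methoxybenzyl)oxy]methyl}-7-(propan-2-yl)-1,3,3a,6,7,7a-hexahydro-2-benzofuran-1-ol (racemate, anomers) | CC(C)[C@H]1CC=C(COCc2ccc(OC)cc2)[C@@H]2COC(O)[C@@H]12 | intermediate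
11 | (diethoxyphosphoryl)acetic acid | OC(=O)CP(=O)(OCC)OCC | starting material
12 | 2-(trimethylsilyl)ethyl (diethoxyphosphoryl)acetate | C[Si](C)(C)CCOC(=O)CP(=O)(OCC)OCC | intermediate
13 | 2-(trimethylsilyl)ethyl 2-(diethoxyphosphoryl)-3-hydroxypropanoate (not isolated) | C[Si](C)(C)CCOC(=O)C(CO)P(=O)(OCC)OCC | intermediate
14 | 2-(trimethylsilyl)ethyl 2-(diethoxyphosphoryl)prop-2-enoate | C[Si](C)(C)CCOC(=O)C(=C)P(=O)(OCC)OCC | intermediate
15 | 2-(trimethylsilyl)ethyl 2-(diethoxyphosphoryl)-3-[(4-methoxybenzyl)oxy]propanoate (formed as its sodium carbanion, not isolated; neutral form drawn) | C[Si](C)(C)CCOC(=O)C(COCc1ccc(OC)cc1)P(=O)(OCC)OCC | intermediate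
16 | rac-2-(trimethylsilyl)ethyl (2E)-3-[(1R,2R,6R)-2-(hydroxymethyl)-3-{[(4-methoxybenzyl)oxy]methyl}-6-(propan-2-yl)cyclohex-3-en-1-yl]-2-{[(4-methoxybenzyl)oxy]methyl}prop-2-enoate (racemate, one enantiomer drawn) | CC(C)[C@H]1CC=C(COCc2ccc(OC)cc2)[C@H](CO)[C@H]1/C=C(\COCc1ccc(OC)cc1)C(=O)OCC[Si](C)(C)C | intermediate
17 | rac-(1R,5R,6R)-2-{[(4-methoxybenzyl)oxy]methyl}-6-[(1E)-2-{[(4-methoxybenzyl)oxy]methyl}-3-oxo-3-[2-(trimethylsilyl)ethoxy]prop-1-en-1-yl]-5-(propan-2-yl)cyclohex-2-ene-1-carboxylic acid (racemate, one enantiomer drawn) | CC(C)[C@H]1CC=C(COCc2ccc(OC)cc2)[C@H](C(=O)O)[C@H]1/C=C(\COCc1ccc(OC)cc1)C(=O)OCC[Si](C)(C)C | intermediate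
18 | rac-2-(trimethylsilyl)ethyl (2E)-3-[(1R,2R,3R,5R,6S)-5-iodo-6-{[(4-methoxybenzyl)oxy]methyl}-8-oxo-3-(propan-2-yl)-7-oxabicyclo[4.2.0]octan-2-yl]-2-{[(4-methoxybenzyl)oxy]methyl}prop-2-enoate (racemate, one enantiomer drawn) | CC(C)[C@H]1C[C@@H](I)[C@]2(COCc3ccc(OC)cc3)OC(=O)[C@@H]2[C@H]1/C=C(\COCc1ccc(OC)cc1)C(=O)OCC[Si](C)(C)C | intermediate
19 | rac-2-(trimethylsilyl)ethyl (2E)-2-{[(4-methoxybenzyl)oxy]methyl}-3-[(1R,2R,3R,6S)-6-{[(4-methoxybenzyl)oxy]methyl}-8-oxo-3-(propan-2-yl)-7-oxabicyclo[4.2.0]octan-2-yl]prop-2-enoate (racemate, one enantiomer drawn) | CC(C)[C@H]1CC[C@]2(COCc3ccc(OC)cc3)OC(=O)[C@@H]2[C@H]1/C=C(\COCc1ccc(OC)cc1)C(=O)OCC[Si](C)(C)C | intermediate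
20 | (1R,2R,3R,6S) enantiomer of 19 (core series) | CC(C)[C@H]1CC[C@]2(COCc3ccc(OC)cc3)OC(=O)[C@@H]2[C@H]1/C=C(\COCc1ccc(OC)cc1)C(=O)OCC[Si](C)(C)C | intermediate
21 | (1S,2S,3S,6R) enantiomer of 19 (acyl series) | CC(C)[C@@H]1CC[C@@]2(COCc3ccc(OC)cc3)OC(=O)[C@H]2[C@@H]1/C=C(\COCc1ccc(OC)cc1)C(=O)OCC[Si](C)(C)C | intermediate
22 | 2-(trimethylsilyl)ethyl (2E)-2-(hydroxymethyl)-3-[(1R,2R,3R,6S)-6-(hydroxymethyl)-8-oxo-3-(propan-2-yl)-7-oxabicyclo[4.2.0]octan-2-yl]prop-2-enoate | CC(C)[C@H]1CC[C@]2(CO)OC(=O)[C@@H]2[C@H]1/C=C(\CO)C(=O)OCC[Si](C)(C)C | intermediate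
23 | 2-(trimethylsilyl)ethyl (5aR,6R,9S,9aR)-9-hydroxy-9-(hydroxymethyl)-1-oxo-6-(propan-2-yl)-1,3,5a,6,7,8,9,9a-octahydro-2-benzoxepine-4-carboxylate | CC(C)[C@H]1CC[C@@](O)(CO)[C@@H]2C(=O)OCC(C(=O)OCC[Si](C)(C)C)=C[C@@H]12 | intermediate
24 | 2-(trimethylsilyl)ethyl (2E)-2-{[(4-methoxybenzyl)oxy]methyl}-3-[(1R,6S)-3-{[(4-methoxybenzyl)oxy]methyl}-6-(propan-2-yl)cyclohex-2-en-1-yl]prop-2-enoate | C[Si](C)(C)CCOC(=O)/C(=C/[C@H]1C=C(COCc2ccc(OC)cc2)CC[C@H]1C(C)C)COCc1ccc(OC)cc1 | intermediate
25 | (2E)-2-{[(4-methoxybenzyl)oxy]methyl}-3-[(1R,6S)-3-{[(4-methoxybenzyl)oxy]methyl}-6-(propan-2-yl)cyclohex-2-en-1-yl]prop-2-enoic acid | OC(=O)/C(=C/[C@H]1C=C(COCc2ccc(OC)cc2)CC[C@H]1C(C)C)COCc1ccc(OC)cc1 | intermediate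
26 | 2-(trimethylsilyl)ethyl ester of 27 (core diol 23 acylated at C14–O by 25) | CC(C)[C@H]1CC[C@@](O)(COC(=O)/C(=C/[C@H]2C=C(COCc3ccc(OC)cc3)CC[C@H]2C(C)C)COCc2ccc(OC)cc2)[C@@H]2C(=O)OCC(C(=O)OCC[Si](C)(C)C)=C[C@@H]12 | intermediate
27 | bis-PMB ether of the target (free C15 acid) | CC(C)[C@H]1CC[C@@](O)(COC(=O)/C(=C/[C@H]2C=C(COCc3ccc(OC)cc3)CC[C@H]2C(C)C)COCc2ccc(OC)cc2)[C@@H]2C(=O)OCC(C(=O)O)=C[C@@H]12 | intermediate
28 | (5aR,6R,9S,9aR)-9-hydroxy-9-({[(2E)-2-(hydroxymethyl)-3-[(1R,6S)-3-(hydroxymethyl)-6-(propan-2-yl)cyclohex-2-en-1-yl]prop-2-enoyl]oxy}methyl)-1-oxo-6-(propan-2-yl)-1,3,5a,6,7,8,9,9a-octahydro-2-benzoxepine-4-carboxylic acid | CC(C)[C@H]1CC[C@@](O)(COC(=O)/C(=C/[C@H]2C=C(CO)CC[C@H]2C(C)C)CO)[C@@H]2C(=O)OCC(C(=O)O)=C[C@@H]12 | target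

Total step count: 22. Longest linear sequence: 17 steps (1–4, 6–8, 11–17, 20–22).

Steps most likely to fail

Step 7. What may go wrong: endo closure competing with the required exo closure, which would lose the trans C1/C6 relationship, or a cycloaddition so slow that the twisted Z-enoate stereomutates first. The fallback replaces kinetic control of C1 by thermodynamic control; it sets out from 8 and comes back at 23. The endo cycloadduct of 8, the cis-fused lactone F1 (C2 cis to C5, C6/C7 still cis), is carried on instead. Mukaiyama hydration (Mn(dpm)3, PhSiH3, O2, i-PrOH, then P(OEt)3) on its convex face should give the tertiary alcohol F2 with the oxygen trans to C5. DIBAL-H gives the lactol F3, and the alkoxide-Michael/Horner–Wadsworth–Emmons sequence of step 11 gives the hydroxy enoate F4. TEMPO/PhI(OAc)2 gives the hydroxy acid F5, which is resolved as in step 15, and DDQ then gives the triol acid F6. Mitsunobu lactonisation (PPh3, DIAD, toluene, high dilution; only the unhindered allylic C3 hydroxyl is activated) gives the cis-fused seven-membered lactone F7. DBU then equilibrates C1, which is α to the lactone carbonyl, to the trans-fused epimer 23. That epimer should be favoured because either chair of the cis-fused lactone places C2 syn-diaxial to the isopropyl group or C5 syn-diaxial to C14.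

Step 11. What may go wrong: epimerisation at C6 of the ring-opened hydroxy aldehyde (drift towards the more stable cis-fused lactol series), and conjugate re-addition of the liberated C2 alkoxide to the new enoate. The fallback uses an acyclic, O-protected aldehyde instead of the lactol; it sets out from 9 and comes back at 16. Aminolysis of 9 with MeNH(OMe)·HCl/i-PrMgCl gives the hydroxy Weinreb amide F8. TBSCl/imidazole gives the silyl ether F9, and DIBAL-H at −78 °C gives the aldehyde F10. Horner–Wadsworth–Emmons reaction with 15 (this time prepared separately from 14 and 4-methoxybenzyl alcohol with catalytic NaH and isolated) under Ba(OH)2·8H2O in wet THF gives the protected enoate F11. HF·pyridine removes the TBS group to give 16.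

Step 17. What may go wrong: ionisation and decarboxylation of the tertiary β-lactone, or base-induced β-elimination, outrunning acyl transfer to the C3 hydroxyl. The fallback hydrolyses the β-lactone and then lactonises by activating the alcohol; it sets out from 22 and comes back at 23. LiOH (1 equiv) in THF/H2O at 0 °C should open the strained β-lactone selectively over the hindered conjugated ester to give the trihydroxy acid F12. Mitsunobu lactonisation (PPh3, DIAD, toluene, high dilution) then closes the seven-membered lactone through the primary allylic C3 hydroxyl to give 23.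

Further compounds
F1 | step 7 | rac-(3aS,7R,7aS)-4-{[(4-methoxybenzyl)oxy]methyl}-7-(propan-2-yl)-3a,6,7,7a-tetrahydro-2-benzofuran-1(3H)-one (cis-fused lactone, racemate) | CC(C)[C@H]1CC=C(COCc2ccc(OC)cc2)[C@H]2COC(=O)[C@@H]12
F2 | step 7 | cis-fused 4-hydroxy-4-{[(4-methoxybenzyl)oxy]methyl}-7-(propan-2-yl)hexahydro-2-benzofuran-1(3H)-one with the hydroxyl trans to C5 (racemate) | CC(C)[C@H]1CC[C@@](O)(COCc2ccc(OC)cc2)[C@H]2COC(=O)[C@@H]12
F3 | step 7 | lactol of F2 (racemate, anomers) | CC(C)[C@H]1CC[C@@](O)(COCc2ccc(OC)cc2)[C@H]2COC(O)[C@@H]12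
F4 | step 7 | 2-(trimethylsilyl)ethyl (2E)-3-[3-hydroxy-2-(hydroxymethyl)-3-{[(4-methoxybenzyl)oxy]methyl}-6-(propan-2-yl)cyclohexyl]-2-{[(4-methoxybenzyl)oxy]methyl}prop-2-enoate, C1-epimeric series (racemate) | CC(C)[C@H]1CC[C@@](O)(COCc2ccc(OC)cc2)[C@@H](CO)[C@H]1/C=C(\COCc1ccc(OC)cc1)C(=O)OCC[Si](C)(C)C
F5 | step 7 | hydroxy acid from F4, C2 oxidised to CO2H (racemate, then resolved) | CC(C)[C@H]1CC[C@@](O)(COCc2ccc(OC)cc2)[C@@H](C(=O)O)[C@H]1/C=C(\COCc1ccc(OC)cc1)C(=O)OCC[Si](C)(C)C
F6 | step 7 | triol acid from F5 after removal of both PMB groups | CC(C)[C@H]1CC[C@@](O)(CO)[C@@H](C(=O)O)[C@H]1/C=C(\CO)C(=O)OCC[Si](C)(C)C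
F7 | step 7 | 2-(trimethylsilyl)ethyl (5aR,6R,9S,9aS)-9-hydroxy-9-(hydroxymethyl)-1-oxo-6-(propan-2-yl)-1,3,5a,6,7,8,9,9a-octahydro-2-benzoxepine-4-carboxylate (C9a epimer of 23, cis-fused) | CC(C)[C@H]1CC[C@@](O)(CO)[C@H]2C(=O)OCC(C(=O)OCC[Si](C)(C)C)=C[C@@H]12
F8 | step 11 | rac-(1S,2R,6R)-2-(hydroxymethyl)-N-methoxy-3-{[(4-methoxybenzyl)oxy]methyl}-N-methyl-6-(propan-2-yl)cyclohex-3-ene-1-carboxamide, configuration as in 16 | CC(C)[C@H]1CC=C(COCc2ccc(OC)cc2)[C@H](CO)[C@H]1C(=O)N(C)OC
F9 | step 11 | tert-butyldimethylsilyl ether of F8 | CC(C)[C@H]1CC=C(COCc2ccc(OC)cc2)[C@H](CO[Si](C)(C)C(C)(C)C)[C@H]1C(=O)N(C)OC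
F10 | step 11 | aldehyde from F9 (C5 as CHO) | CC(C)[C@H]1CC=C(COCc2ccc(OC)cc2)[C@H](CO[Si](C)(C)C(C)(C)C)[C@H]1C=O
F11 | step 11 | tert-butyldimethylsilyl ether of 16 | CC(C)[C@H]1CC=C(COCc2ccc(OC)cc2)[C@H](CO[Si](C)(C)C(C)(C)C)[C@H]1/C=C(\COCc1ccc(OC)cc1)C(=O)OCC[Si](C)(C)C
F12 | step 17 | (1R,2S,5R,6R)-2-hydroxy-2-(hydroxymethyl)-6-[(1E)-2-(hydroxymethyl)-3-oxo-3-[2-(trimethylsilyl)ethoxy]prop-1-en-1-yl]-5-(propan-2-yl)cyclohexane-1-carboxylic acid | CC(C)[C@H]1CC[C@@](O)(CO)[C@H](C(=O)O)[C@H]1/C=C(\CO)C(=O)OCC[Si](C)(C)C
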